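**Retrosynthetic overview**
1. Feature: ring C is 1,2,3-trisubstituted (C1 ethano chain to ring B, C2 ether oxygen to ring D, C3 hydroxyl). These three atoms map onto C3, C2 and C1 of a 2-aryloxy-3-alkylcyclohex-2-enone, so ring C is carried as a cyclohexanone from cyclohexane-1,3-dione and aromatized late.
2. Key disconnection: the C2(ring C)–O(ring D) ether. The ring D phenoxide attacks C2 of a 2,3-epoxy ketone, water is lost, and the 18-membered ring closes.
3. Seco precursor: ring B–CH2CH2–ring C bond by 9-BBN hydroboration and B-alkyl Suzuki coupling of a ring B styrene with 3-bromocyclohex-2-enone, then epoxidation; A–O–B ether by Chan–Lam coupling; D–A ethano bridge by Wittig olefination and hydrogenation.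
4. Ring order: rings A, B and D are bought as arenes and the ring C carbocycle as the dione; the macrocycle is the only ring closed (step 10); ring C becomes aromatic in step 11; the ring A methyl ether is cleaved in step 12.

Key step: step 10

Remark: marchantin C has no stereocentre. The epoxy ketones and the hydroxy ketone of steps 8–10 are racemic and their centres are erased in step 10. [3-(Benzyloxy)-4-methoxyphenyl]methanol is taken as a commercial starting material. The ring D phenol is carried as a triisopropylsilyl ether, which is base-stable and is removed under buffered fluoride.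

**Route**

Step 1
Reactants: 1 3-hydroxybenzaldehyde
Product: 2 3-(triisopropylsilyloxy)benzaldehyde
Conditions: TIPSCl, imidazole, DMF, rt
Reagents that add atoms: triisopropylsilyl chloride, CC(C)[Si](Cl)(C(C)C)C(C)C
Why: Imidazole-promoted silylation of a phenol gives an aryl triisopropylsilyl ether that should withstand hydrogenation and the mildly basic steps 3, 5, 7 and 8 and is cleaved by fluoride in step 9 (silyl ether protection).

Step 2
Reactants: 3 [3-(benzyloxy)-4-methoxyphenyl]methanol
Product: 4 [3-(benzyloxy)-4-methoxybenzyl]triphenylphosphonium bromide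
Conditions: PPh3·HBr, MeCN, reflux
Reagents that add atoms: triphenylphosphine hydrobromide, [Br-].[PH+](c1ccccc1)(c1ccccc1)c1ccccc1
Why: Electron-rich benzylic alcohols are converted directly into benzylphosphonium bromides by this weak acid salt (ionization assisted by the para methoxy group, capture by PPh3), and the aryl benzyl ether should be stable to it (phosphonium salt formation).

Step 3
Reactants: 4 [3-(benzyloxy)-4-methoxybenzyl]triphenylphosphonium bromide; 2 3-(triisopropylsilyloxy)benzaldehyde
Product: 6 2-(benzyloxy)-1-methoxy-4-{2-[3-(triisopropylsilyloxy)phenyl]ethenyl}benzene (E/Z mixture), via benzylic phosphorus ylide 5 (not isolated)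
Conditions: NaN(SiMe3)2, THF, 0 °C; then 2, 0 °C to rt
Reagents that add atoms: none
Why: Wittig olefination of a semi-stabilized benzylic ylide with an aromatic aldehyde is reliable, and the alkene geometry is irrelevant because the double bond is saturated in step 4.

Step 4
Reactants: 6 2-(benzyloxy)-1-methoxy-4-{2-[3-(triisopropylsilyloxy)phenyl]ethenyl}benzene
Product: 7 2-methoxy-5-{2-[3-(triisopropylsilyloxy)phenyl]ethyl}phenol
Conditions: H2 (1 atm), 10% Pd/C, EtOAc, rt
Reagents that add atoms: none
Why: Catalytic hydrogenation saturates the stilbene and hydrogenolyses the benzyl ether in one operation, which frees only the ring A phenol while the silyl ether on ring D is inert.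

Step 5
Reactants: 7 2-methoxy-5-{2-[3-(triisopropylsilyloxy)phenyl]ethyl}phenol; 8 4-vinylphenylboronic acid
Product: 9 triisopropyl(3-{2-[4-methoxy-3-(4-vinylphenoxy)phenyl]ethyl}phenoxy)silane
Conditions: Cu(OAc)2 (2 equiv), pyridine, 4 Å molecular sieves, CH2Cl2, air, rt
Reagents that add atoms: none
Why: Chan–Lam oxidative C–O coupling of a phenol with an arylboronic acid runs at room temperature with an amine base, which should preserve the silyl ether and the vinyl group, and ortho-methoxy phenols are accepted substrates.

Step 6
Reactants: 10 cyclohexane-1,3-dione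
Product: 11 3-bromocyclohex-2-en-1-one
Conditions: Ph3PBr2, Et3N, CH2Cl2, 0 °C to rt
Reagents that add atoms: dibromotriphenylphosphorane, BrP(Br)(c1ccccc1)(c1ccccc1)c1ccccc1
Why: The enol oxygen of the dione is activated as an oxyphosphonium leaving group and bromide adds and eliminates at the β-carbon (vinylogous acid bromide formation).

Step 7
Reactants: 9 triisopropyl(3-{2-[4-methoxy-3-(4-vinylphenoxy)phenyl]ethyl}phenoxy)silane; 11 3-bromocyclohex-2-en-1-one
Product: 13 3-{2-[4-(2-methoxy-5-{2-[3-(triisopropylsilyloxy)phenyl]ethyl}phenoxy)phenyl]ethyl}cyclohex-2-en-1-one, via B-alkyl-9-BBN borane 12 (not isolated)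
Conditions: 9-BBN, THF, 0 °C to rt; then 11, PdCl2(dppf) (5 mol%), AsPh3, Cs2CO3, DMF–H2O, rt
Reagents that add atoms: none
Why: Anti-Markovnikov hydroboration of the styrene places boron on the terminal carbon, and the B-alkyl Suzuki–Miyaura coupling of such boranes with β-bromo enones proceeds at room temperature under carbonate, which the silyl ether should survive.

Step 8
Reactants: 13 3-{2-[4-(2-methoxy-5-{2-[3-(triisopropylsilyloxy)phenyl]ethyl}phenoxy)phenyl]ethyl}cyclohex-2-en-1-one
Product: 14 racemic cis-fused 2,3-epoxy ketone of 13 (ring D silyl ether)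
Conditions: 30% aq H2O2, NaOH (0.3 equiv), MeOH–THF, 0 °C
Reagents that add atoms: hydrogen peroxide, OO
Why: Weitz–Scheffer nucleophilic epoxidation (conjugate addition of hydroperoxide, then closure of the enolate onto the O–O bond) is the standard route to 3-alkyl-2,3-epoxycyclohexanones; the oxirane can only be cis-fused, so the two new stereocentres form as one racemic pair, and both are erased in step 10.

Step 9
Reactants: 14 racemic cis-fused 2,3-epoxy ketone of 13 (ring D silyl ether)
Product: 15 seco phenol epoxy ketone (free ring D phenol, racemic)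
Conditions: Bu4NF–AcOH (1:1), THF, 0 °C
Reagents that add atoms: none
Why: Fluoride cleaves the aryl O–Si bond and the acetic acid buffer protonates the phenoxide as it forms, so the epoxy ketone should not meet a free phenoxide at preparative concentration (buffered desilylation).

Step 10
Reactants: 15 seco phenol epoxy ketone (free ring D phenol, racemic)
Product: 17 macrocyclic 2-aryloxy-3-alkylcyclohex-2-enone, via trans hydroxy ketone 16 (not isolated)
Conditions: Cs2CO3 (2 equiv), DMF, 70 °C, syringe-pump addition of 15 to about 2 mM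
Reagents that add atoms: none
Why: Proposed new method: Cs2CO3 deprotonates only the ring D phenol, whose phenoxide attacks the secondary, carbonyl-activated C2 of the oxirane anti to the epoxide oxygen (SN2, inversion) to give hydroxy ketone 16; the C2–H, now flanked by carbonyl and aryloxy, is removed and the tertiary C3 hydroxide leaves by E1cB to give enone 17. The closest known reaction is the base-mediated opening of 2,3-epoxycyclohexanones by phenols between two molecules, which gives 2-aryloxycyclohex-2-enones; its use to close a macrocycle is the unproven part. The 18-membered ring closes in the 18-exo-tet mode, because the breaking C2–O bond lies outside the ring being formed, and the chain on C3 already sits on the face from which the phenoxide must approach. No stereocentre remains in 17; the two transient centres of 16 follow from the inversion at C2 and are lost on dehydration. The step needs attack at C2 and not at C3, which the carbonyl activation of C2 and the fully substituted C3 should secure, and it needs ring closure over oligomerization, which slow addition to high dilution should secure. The weak base should leave the ketone α-position C6 alone, so that Favorskii-type and retro-aldol pathways stay minor.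

Step 11
Reactants: 17 macrocyclic 2-aryloxy-3-alkylcyclohex-2-enone
Product: 19 marchantin C ring A methyl ether, via cyclohexa-2,5-dienone 18 (not isolated)
Conditions: Pd(O2CCF3)2 (10 mol%), 2-(dimethylamino)pyridine (20 mol%), TsOH·H2O (40 mol%), O2 (1 atm), DMSO, 80 °C
Reagents that add atoms: none
Why: Palladium-catalysed aerobic dehydrogenation of cyclohexenones to phenols (palladium enolate at C6, β-hydride elimination from C5, tautomerization of dienone 18, reoxidation of the palladium hydride by O2) turns the carbonyl carbon into the C3 hydroxyl of ring C next to the C2 aryloxy group and the C1 ethano chain.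

Step 12
Reactants: 19 marchantin C ring A methyl ether
Product: 21 marchantin C, via bis(dibromoboryl) ether 20 (not isolated)
Conditions: BBr3, CH2Cl2, −78 to 0 °C; then H2O
Reagents that add atoms: none
Why: BBr3 cleaves the aryl methyl ether by bromide attack on the methyl group of the boron-complexed ether and leaves the diaryl ethers intact, since an sp2 carbon cannot undergo that displacement (Lewis acid ether cleavage, then hydrolysis of the aryl borates).

**Compound list**
1 | 3-hydroxybenzaldehyde | O=Cc1cccc(O)c1 | starting material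
2 | 3-(triisopropylsilyloxy)benzaldehyde | O=Cc1cccc(O[Si](C(C)C)(C(C)C)C(C)C)c1 | intermediate
3 | [3-(benzyloxy)-4-methoxyphenyl]methanol | COc1ccc(CO)cc1OCc1ccccc1 | starting material
4 | [3-(benzyloxy)-4-methoxybenzyl]triphenylphosphonium bromide | COc1ccc(C[P+](c2ccccc2)(c2ccccc2)c2ccccc2)cc1OCc1ccccc1.[Br-] | intermediate
5 | [3-(benzyloxy)-4-methoxybenzylidene]triphenylphosphorane (ylide, formed in the flask) | COc1ccc(C=P(c2ccccc2)(c2ccccc2)c2ccccc2)cc1OCc1ccccc1 | intermediate
6 | 2-(benzyloxy)-1-methoxy-4-{2-[3-(triisopropylsilyloxy)phenyl]ethenyl}benzene, E/Z mixture | COc1ccc(C=Cc2cccc(O[Si](C(C)C)(C(C)C)C(C)C)c2)cc1OCc1ccccc1 | intermediate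
7 | 2-methoxy-5-{2-[3-(triisopropylsilyloxy)phenyl]ethyl}phenol | COc1ccc(CCc2cccc(O[Si](C(C)C)(C(C)C)C(C)C)c2)cc1O | intermediate
8 | 4-vinylphenylboronic acid | C=Cc1ccc(cc1)B(O)O | starting material
9 | triisopropyl(3-{2-[4-methoxy-3-(4-vinylphenoxy)phenyl]ethyl}phenoxy)silane | COc1ccc(CCc2cccc(O[Si](C(C)C)(C(C)C)C(C)C)c2)cc1Oc1ccc(C=C)cc1 | intermediate
10 | cyclohexane-1,3-dione | O=C1CCCC(=O)C1 | starting material
11 | 3-bromocyclohex-2-en-1-one | O=C1C=C(Br)CCC1 | intermediate
12 | 9-{2-[4-(2-methoxy-5-{2-[3-(triisopropylsilyloxy)phenyl]ethyl}phenoxy)phenyl]ethyl}-9-borabicyclo[3.3.1]nonane (formed in the flask) | COc1ccc(CCc2cccc(O[Si](C(C)C)(C(C)C)C(C)C)c2)cc1Oc1ccc(CCB2C3CCCC2CCC3)cc1 | intermediate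
13 | 3-{2-[4-(2-methoxy-5-{2-[3-(triisopropylsilyloxy)phenyl]ethyl}phenoxy)phenyl]ethyl}cyclohex-2-en-1-one | COc1ccc(CCc2cccc(O[Si](C(C)C)(C(C)C)C(C)C)c2)cc1Oc1ccc(CCC2=CC(=O)CCC2)cc1 | intermediate
14 | 2,3-epoxy ketone of 13, racemic, cis-fused oxirane, one enantiomer drawn | O=C1CCC[C@]2(CCc3ccc(Oc4cc(CCc5cccc(O[Si](C(C)C)(C(C)C)C(C)C)c5)ccc4OC)cc3)O[C@H]12 | intermediate
15 | seco phenol epoxy ketone (14 with free ring D phenol), racemic, one enantiomer drawn | O=C1CCC[C@]2(CCc3ccc(Oc4cc(CCc5cccc(O)c5)ccc4OC)cc3)O[C@H]12 | intermediate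
16 | macrocyclic 2-aryloxy-3-hydroxy ketone, racemic, aryloxy at C2 trans to the C3 hydroxyl, one enantiomer drawn (formed in the flask) | O=C1CCC[C@@]2(O)CCc3ccc(cc3)Oc4cc(ccc4OC)CCc5cccc(c5)O[C@@H]12 | intermediate
17 | macrocyclic 2-aryloxy-3-alkylcyclohex-2-enone | O=C1CCCC2=C1Oc1cccc(c1)CCc1ccc(OC)c(c1)Oc1ccc(CC2)cc1 | intermediate
18 | macrocyclic 2-aryloxy-3-alkylcyclohexa-2,5-dienone, keto tautomer of 19 (formed in the flask) | O=C1C=CCC2=C1Oc1cccc(c1)CCc1ccc(OC)c(c1)Oc1ccc(CC2)cc1 | intermediate
19 | marchantin C ring A methyl ether | COc1ccc2cc1Oc1ccc(cc1)CCc1cccc(O)c1Oc1cccc(c1)CC2 | intermediate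
20 | bis(dibromoboryl) ether of marchantin C (formed in the flask) | BrB(Br)Oc1ccc2cc1Oc1ccc(cc1)CCc1cccc(OB(Br)Br)c1Oc1cccc(c1)CC2 | intermediate
21 | marchantin C | Oc1ccc2cc1Oc1ccc(cc1)CCc1cccc(O)c1Oc1cccc(c1)CC2 | target

**Step count**
Total: 12 steps. Longest linear sequence: 10 steps (steps 1, 3, 4, 5, 7, 8, 9, 10, 11, 12); steps 2 and 6 are side branches.

**Steps most likely to fail**

1. Step 10 (the step beyond known chemistry). Ring closure may be slower than etherification between molecules, giving oligomers, or the epoxy ketone may decay under base (Favorskii-type contraction, retro-aldol cleavage of 16) before the hindered C2 is attacked.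
Fallback, known chemistry: it sets out from 8, with 11 and 1 as the other numbered inputs, and comes back at 17. The ether is made between two molecules and the ring is closed at the D–A ethano bridge by Wittig olefination.
- Chan–Lam coupling of commercial 3-hydroxy-4-methoxybenzyl alcohol (COc1ccc(CO)cc1O) with 8 under the conditions of step 5 should give the styrene alcohol F1.
- 9-BBN (2.2 equiv, one for the hydroxyl) converts it into the bis-boron species F2, which is coupled in the same flask with 11 as in step 7 to the enone alcohol F3.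
- H2O2/NaOH as in step 8 gives the racemic epoxy ketone alcohol F4.
- F4 and an excess of 1 with Cs2CO3 in DMF at 60 °C and 0.2 M should give, through the trans hydroxy ketone F5, the aryloxy enone aldehyde F6 by the known opening and dehydration between two molecules.
- PPh3·HBr in MeCN converts the benzylic alcohol into the phosphonium bromide F7.
- Slow addition of F7 to NaOMe in CH2Cl2–MeOH at high dilution forms the ylide F8, which closes the 18-membered ring as the macrocyclic stilbene F9 (E/Z mixture).
- Hydrogenation of the disubstituted alkene (H2, 5% Pd/C, EtOAc, stopped after one equivalent, or diimide from TsNHNH2 and NaOAc) returns to 17; the tetrasubstituted enol ether double bond should reduce far more slowly.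

2. Step 11. Palladium enolate formation at C6 of the hindered, macrocycle-bound enone may be slow, so that the dehydrogenation stalls while the benzylic bridges are oxidized or the enol ether is hydrolysed by the acid.
Fallback: it sets out from 17 and comes back at 19. Kinetic deprotonation at C6 with LiN(SiMe3)2 in THF at −78 °C and trapping with PhSeCl should give the racemic 6-(phenylselanyl) ketone F10. Oxidation with 30% H2O2 and pyridine in CH2Cl2 at 0 °C to rt gives the selenoxide F11, whose syn-elimination forms dienone 18, which tautomerizes to 19 (selenoxide elimination in two stages in place of catalytic dehydrogenation).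

3. Step 5. Coupling at the ortho-methoxy phenol may be sluggish, so that protodeboronation, homocoupling and oxidation of the boronic acid consume the partner.
Fallback: it sets out from 7 and comes back at 9. Palladium-catalysed C–O cross-coupling (Buchwald–Hartwig etherification) of 7 with 4-bromobenzaldehyde (Pd(OAc)2, 2-(di-tert-butylphosphino)-2',4',6'-triisopropylbiphenyl, K3PO4, toluene, 100 °C) should give the diaryl ether aldehyde F12. Methylenetriphenylphosphorane F13 (from Ph3PCH3Br and NaN(SiMe3)2, THF, 0 °C) then converts the aldehyde into the vinyl group of 9.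

**Further compounds**
F1 | step 10 | [4-methoxy-3-(4-vinylphenoxy)phenyl]methanol | COc1ccc(CO)cc1Oc1ccc(C=C)cc1
F2 | step 10 | bis-boron species of F1 (O-borinate and B-alkyl-9-BBN, formed in the flask) | COc1ccc(COB2C3CCCC2CCC3)cc1Oc1ccc(CCB2C3CCCC2CCC3)cc1
F3 | step 10 | 3-(2-{4-[5-(hydroxymethyl)-2-methoxyphenoxy]phenyl}ethyl)cyclohex-2-en-1-one | COc1ccc(CO)cc1Oc1ccc(CCC2=CC(=O)CCC2)cc1
F4 | step 10 | 2,3-epoxy ketone of F3, racemic, cis-fused oxirane, one enantiomer drawn | O=C1CCC[C@]2(CCc3ccc(Oc4cc(CO)ccc4OC)cc3)O[C@H]12
F5 | step 10 | 2-(3-formylphenoxy)-3-hydroxy ketone from F4 and 1, racemic, aryloxy trans to hydroxyl (formed in the flask) | O=C1CCC[C@@](O)(CCc2ccc(Oc3cc(CO)ccc3OC)cc2)[C@H]1Oc1cccc(C=O)c1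
F6 | step 10 | 3-{[2-(2-{4-[5-(hydroxymethyl)-2-methoxyphenoxy]phenyl}ethyl)-6-oxocyclohex-1-en-1-yl]oxy}benzaldehyde | O=Cc1cccc(OC2=C(CCc3ccc(Oc4cc(CO)ccc4OC)cc3)CCCC2=O)c1
F7 | step 10 | benzylic triphenylphosphonium bromide of F6 | [Br-].O=Cc1cccc(OC2=C(CCc3ccc(Oc4cc(C[P+](c5ccccc5)(c5ccccc5)c5ccccc5)ccc4OC)cc3)CCCC2=O)c1
F8 | step 10 | ylide of F7 (formed in the flask) | O=Cc1cccc(OC2=C(CCc3ccc(Oc4cc(C=P(c5ccccc5)(c5ccccc5)c5ccccc5)ccc4OC)cc3)CCCC2=O)c1
F9 | step 10 | macrocyclic stilbene enone, E/Z mixture | O=C1CCCC2=C1Oc1cccc(c1)C=Cc1ccc(OC)c(c1)Oc1ccc(CC2)cc1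
F10 | step 11 | 6-(phenylselanyl) derivative of 17, racemic | O=C1C([Se]c3ccccc3)CCC2=C1Oc1cccc(c1)CCc1ccc(OC)c(c1)Oc1ccc(CC2)cc1
F11 | step 11 | selenoxide of F10, diastereomer mixture (formed in the flask) | O=C1C([Se](=O)c3ccccc3)CCC2=C1Oc1cccc(c1)CCc1ccc(OC)c(c1)Oc1ccc(CC2)cc1
F12 | step 5 | 4-(2-methoxy-5-{2-[3-(triisopropylsilyloxy)phenyl]ethyl}phenoxy)benzaldehyde | COc1ccc(CCc2cccc(O[Si](C(C)C)(C(C)C)C(C)C)c2)cc1Oc1ccc(C=O)cc1
F13 | step 5 | methylenetriphenylphosphorane (formed in the flask) | C=P(c1ccccc1)(c1ccccc1)c1ccccc1
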